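**Retrosynthetic overview** (chain numbered C1 = lactone carbonyl to C20)
- Target ⇒ C11 carbinol by hydroxyl-directed anti reduction and, just before it in the same flask, the C9–O bond by boron-templated conjugate hydration of a δ-hydroxy enone directed by C7–OH (key C–O bond; sets C9 and relays to C11).
- δ-Hydroxy enone ⇒ cross-metathesis of a lactone-bearing homoallylic alcohol with dodec-1-en-3-one (from decanoyl chloride and a vinylstannane).
- The only ring, the 5,6-dihydropyran-2-one, is closed early by ring-closing metathesis of a mono-acrylate, before the polyol chain is grown.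
- Mono-acrylate ⇒ single O-acylation of C2-symmetric (4S,6S)-nona-1,8-diene-4,6-diol (homotopic hydroxyls) ⇒ two-directional allylation of propane-1,3-diol (sets C5 and C7, anti).

Assumption: the target is (6S)-6-[(2S,4S,6R)-2,4,6-trihydroxypentadecyl]-5,6-dihydro-2H-pyran-2-one, i.e. C5/C7 anti, C7/C9 syn, C9/C11 anti.

**Step 1**
Reactants: 1 propane-1,3-diol; 2 allyl acetate
Product: 4 (4S,6S)-nona-1,8-diene-4,6-diol, via mono-allyl diol 3 (not isolated)
Conditions: [Ir(cod)Cl]2 (5 mol%), (S)-Cl,MeO-BIPHEP (10 mol%), 4-chloro-3-nitrobenzoic acid (20 mol%), Cs2CO3 (40 mol%), 2 (10 equiv), 1,4-dioxane, 90 °C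
Reagents that add atoms: none
Why: Two-directional iridium-catalysed transfer-hydrogenative carbonyl allylation (Krische allylation), in which each CH2OH is dehydrogenated and allylated on the chiral catalyst formed in the flask, so the (S)-ligand sets both carbinol centres (C5 and C7 of the target, 1,3-anti) and the ee of the C2-symmetric diol is raised by loss of the minor enantiomer of the first addition into a separable diastereomer; the sense of induction is confirmed by Mosher analysis on the first batch and the (R)-ligand is used if it proves opposite.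

**Step 2**
Reactants: 4 (4S,6S)-nona-1,8-diene-4,6-diol; 5 acryloyl chloride
Product: 6 (4S,6S)-6-hydroxynona-1,8-dien-4-yl prop-2-enoate
Conditions: 5 (1.0 equiv), iPr2NEt (1.2 equiv), CH2Cl2, −78 → −30 °C; unreacted 4 recycled
Reagents that add atoms: none
Why: Statistical mono-O-acylation in which the two hydroxyls of the C2-symmetric diol are homotopic, so any single acylation gives the same ester, no stereocentre is made or touched, and 1,3-acyl migration is degenerate.

**Step 3**
Reactants: 7 decanoyl chloride; 8 tributyl(vinyl)stannane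
Product: 9 dodec-1-en-3-one
Conditions: PdCl2(PPh3)2 (2 mol%), BHT (trace), THF, 50 °C; used fresh
Reagents that add atoms: none
Why: Stille acylation (palladium-catalysed acyl chloride–vinylstannane coupling) stops cleanly at the alkyl vinyl ketone because the tin reagent does not add to the product; no stereocentre.

**Step 4**
Reactants: 6 (4S,6S)-6-hydroxynona-1,8-dien-4-yl prop-2-enoate; 9 dodec-1-en-3-one
Product: 11 (6S)-6-[(2S,4E)-2-hydroxy-6-oxopentadec-4-en-1-yl]-5,6-dihydro-2H-pyran-2-one, via allyl lactone 10 (not isolated)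
Conditions: second-generation Hoveyda–Grubbs catalyst RuCl2(H2IMes)(=CH–C6H4-2-OiPr) (5 mol%), CH2Cl2 (0.01 M), ethene (1 atm), 40 °C; then Ar purge, concentrate to 0.1 M, 9 (3 equiv), catalyst (3 mol%), 40 °C
Reagents that add atoms: none
Why: Ring-closing metathesis joins the acrylate to the allyl group on the same carbinol carbon to give the six-membered α,β-unsaturated lactone, which is inert to further metathesis and so acts as a sink while ethene keeps re-opening any cycloheptene formed from the two allyl groups, and cross-metathesis of the remaining terminal alkene with the electron-poor vinyl ketone then gives the (E)-enone; no stereocentre is touched.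

**Step 5**
Reactants: 11 (6S)-6-[(2S,4E)-2-hydroxy-6-oxopentadec-4-en-1-yl]-5,6-dihydro-2H-pyran-2-one
Product: 14 (6S)-6-[(2S,4S,6R)-2,4,6-trihydroxypentadecyl]-5,6-dihydro-2H-pyran-2-one, via cyclic borate 12 (not isolated), via dihydroxy ketone 13 (not isolated)
Conditions: B(OH)3 (1.5 equiv), iPr2NEt (1.5 equiv), N,N'-bis[3,5-bis(trifluoromethyl)phenyl]thiourea (10 mol%), MeCN–THF 4:1, 23 °C; then AcOH (1:1 v/v with MeCN), H2O (3 equiv), Me4NBH(OAc)3 (8 equiv), −30 °C; aq. KNaC4H4O6, MeOH co-evaporation
Reagents that add atoms: boric acid, OB(O)O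
Why: Proposed new method: boric acid serves as a traceless, hydroxyl-directed hydroxide carrier, in that the C7–OH of 11 forms a borate monoester whose amine-generated tetrahedral hydroxyborate delivers a B–OH oxygen to C9 of the thiourea-activated enone through a six-membered chair transition state with both chain substituents equatorial (delivery to the lactone alkene would need an eight-membered one), giving reversibly and under thermodynamic control the cis-4,6-disubstituted cyclic borate 12 (C7/C9 syn), whose labile B–O bonds are cleaved by wet AcOH so that the freed C9–OH binds the acetoxyborohydride and delivers hydride intramolecularly to the protonated C11 ketone (Evans–Saksena reduction, C9/C11 anti); the closest known reaction types are the arylboronic acid/amine-mediated oxa-Michael addition to δ-hydroxy enones and the hemiacetal oxa-Michael route to syn-1,3-diols, whereas boric acid in this role, an unsaturated lactone in the substrate and the direct hand-over to the directed reduction have not been shown.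

**Compound list**
1 | propane-1,3-diol | OCCCO | starting material
2 | allyl acetate | CC(=O)OCC=C | starting material
3 | (3S)-hex-5-ene-1,3-diol | C=CC[C@H](O)CCO | intermediate
4 | (4S,6S)-nona-1,8-diene-4,6-diol | C=CC[C@H](O)C[C@H](CC=C)O | intermediate
5 | acryloyl chloride | C=CC(=O)Cl | starting material
6 | (4S,6S)-6-hydroxynona-1,8-dien-4-yl prop-2-enoate | C=CC[C@H](O)C[C@H](CC=C)OC(=O)C=C | intermediate
7 | decanoyl chloride | CCCCCCCCCC(=O)Cl | starting material
8 | tributyl(vinyl)stannane | C=C[Sn](CCCC)(CCCC)CCCC | starting material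
9 | dodec-1-en-3-one | C=CC(=O)CCCCCCCCC | intermediate
10 | (6S)-6-[(2S)-2-hydroxypent-4-en-1-yl]-5,6-dihydro-2H-pyran-2-one | C=CC[C@H](O)C[C@@H]1CC=CC(=O)O1 | intermediate
11 | (6S)-6-[(2S,4E)-2-hydroxy-6-oxopentadec-4-en-1-yl]-5,6-dihydro-2H-pyran-2-one | CCCCCCCCCC(=O)/C=C/C[C@H](O)C[C@@H]1CC=CC(=O)O1 | intermediate
12 | (6S)-6-{[(4S,6R)-2-hydroxy-6-(2-oxoundecyl)-1,3,2-dioxaborinan-4-yl]methyl}-5,6-dihydro-2H-pyran-2-one | CCCCCCCCCC(=O)C[C@H]1C[C@@H](C[C@@H]2CC=CC(=O)O2)OB(O)O1 | intermediate
13 | (6S)-6-[(2S,4R)-2,4-dihydroxy-6-oxopentadecyl]-5,6-dihydro-2H-pyran-2-one | CCCCCCCCCC(=O)C[C@H](O)C[C@H](O)C[C@@H]1CC=CC(=O)O1 | intermediate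
14 | (6S)-6-[(2S,4S,6R)-2,4,6-trihydroxypentadecyl]-5,6-dihydro-2H-pyran-2-one | CCCCCCCCC[C@@H](O)C[C@H](O)C[C@H](O)C[C@@H]1CC=CC(=O)O1 | target

**Step count**
Total steps: 5. Longest linear sequence: 4 (steps 1, 2, 4, 5; step 3 is a one-step side branch).

**Three steps most likely to fail**

Step 5 (the proposed new step). The hydroxyborate from boric acid may be too weak a nucleophile, or boron may not be released before the reduction. The fallback uses known chemistry, sets out from 11 and comes back at 13. PhB(OH)2 (1.2 equiv) with a tertiary amine–thiourea catalyst in CH2Cl2 gives the cyclic phenylboronate F1 by the established boronate-directed oxa-Michael addition. Oxidative cleavage with 30% H2O2 in pH 7 phosphate buffer/THF at 0 °C releases 13, which is isolated this time. A separate Evans–Saksena reduction (Me4NBH(OAc)3, AcOH–MeCN, −30 °C) then gives 14.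

Step 4. Ring closure of the two allyl groups to a cycloheptene may compete with the acrylate ring closure despite the ethene atmosphere. The fallback changes the order so that the ring-closing substrate has only one terminal alkene; it sets out from 4 and 9 and comes back at 13. Cross-metathesis of excess 4 (3 equiv) with 9 (same catalyst, CH2Cl2, 40 °C) gives the mono-enone diol F2. Bi(NO3)3·5H2O-catalysed hemiacetal/oxa-conjugate addition with acetaldehyde (CH2Cl2, 23 °C) gives the all-cis ethylidene acetal F3, in which C7/C9 are syn and only the C5 hydroxyl is free. Acryloyl chloride/iPr2NEt gives the acrylate F4, and ring-closing metathesis gives the lactone acetal F5. Hydrolysis of the acetal with 80% aqueous AcOH at 45 °C gives 13, which is reduced as in the second stage of step 5.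

Step 2. Statistical mono-acylation may give little more than half of 6, with bis-acrylate as waste. The fallback sets out from 4 and comes back at 6. Bu2SnO in refluxing toluene with removal of water gives the stannylene acetal F6, and acryloyl chloride (1.0 equiv, CH2Cl2, 0 °C) acylates it once to give 6 after aqueous work-up.

**Further compounds**
F1 | step 5 | (6S)-6-{[(4S,6R)-6-(2-oxoundecyl)-2-phenyl-1,3,2-dioxaborinan-4-yl]methyl}-5,6-dihydro-2H-pyran-2-one | CCCCCCCCCC(=O)C[C@H]1C[C@@H](C[C@@H]2CC=CC(=O)O2)OB(c3ccccc3)O1
F2 | step 4 | (4S,6S,8E)-4,6-dihydroxynonadeca-1,8-dien-10-one | C=CC[C@H](O)C[C@@H](O)C/C=C/C(=O)CCCCCCCCC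
F3 | step 4 | 1-[(2R,4R,6R)-6-[(2S)-2-hydroxypent-4-en-1-yl]-2-methyl-1,3-dioxan-4-yl]undecan-2-one | CCCCCCCCCC(=O)C[C@H]1C[C@@H](C[C@@H](O)CC=C)O[C@@H](C)O1
F4 | step 4 | (2S)-1-[(2R,4S,6R)-2-methyl-6-(2-oxoundecyl)-1,3-dioxan-4-yl]pent-4-en-2-yl prop-2-enoate | CCCCCCCCCC(=O)C[C@H]1C[C@@H](C[C@H](CC=C)OC(=O)C=C)O[C@@H](C)O1
F5 | step 4 | (6S)-6-{[(2R,4S,6R)-2-methyl-6-(2-oxoundecyl)-1,3-dioxan-4-yl]methyl}-5,6-dihydro-2H-pyran-2-one | CCCCCCCCCC(=O)C[C@H]1C[C@@H](C[C@@H]2CC=CC(=O)O2)O[C@@H](C)O1
F6 | step 2 | (4S,6S)-2,2-dibutyl-4,6-di(prop-2-en-1-yl)-1,3,2-dioxastanninane | C=CC[C@H]1C[C@H](CC=C)O[Sn](CCCC)(CCCC)O1
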